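Everything rests on cutting ring B at C3–C4 and C1–C6. Ring B is a phenol in which C2–OH lies between C1, the carbon that carries the stereogenic methine, and C3–OMe, while the styryl arm sits para at C5: the pattern of a ketone carbon flanked by two methylenes, joined to a three-carbon dialdehyde. Condensing an enantiopure, benzyl-protected methoxymethyl ketone that already holds rings A and C and the stereocentre with sodium nitromalonaldehyde should close ring B as a 4-nitrophenol with every substituent in place in one operation. The nitro group at C5 is then the handle, through the diazonium salt, for the ring D styryl unit.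

Key step: step 6

Remarks on the chemistry
- Ring A = 4-hydroxy-3-methoxyphenyl, ring C = 2,4-dihydroxyphenyl, ring D = 3,5-dihydroxyphenyl. Ring B is numbered C1 (bears the methine), C2 (OH), C3 (OMe), C4 (H), C5 (styryl, first nitro), C6 (H).
- Assumption: 2,4-bis(benzyloxy)benzaldehyde, 4-(benzyloxy)-3-methoxyphenylboronic acid, sodium nitromalonaldehyde (monohydrate, kept moist because the dry salt is impact-sensitive) and 3,5-diacetoxystyrene are taken as catalogue compounds.
- Benzyl ethers cannot be hydrogenolysed once the stilbene exists. They are therefore kept only as far as the annulation, which needs base-stable ethers, and are exchanged for acetates directly afterwards. The acetates also deactivate rings A and C toward the diazonium ion and fall off together in the last step under mild methanolysis.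
- The descriptor changes from R in ketone 10 to S from compound 12 onward only because ring B outranks ring A in the CIP order. The spatial arrangement is the same throughout.

Step 1
Reactants: 1 2,4-bis(benzyloxy)benzaldehyde; 2 (methoxymethyl)triphenylphosphonium chloride
Product: 3 2,4-bis(benzyloxy)-1-(2-methoxyethenyl)benzene (E/Z mixture)
Conditions: KOtBu, THF, 0 °C to rt
Reagents that add atoms: none
Why: Wittig olefination of a non-enolisable aryl aldehyde with the methoxymethylidene ylide is a standard one-carbon homologation, and the E/Z mixture is of no consequence because both isomers hydrolyse to the same aldehyde.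

Step 2
Reactants: 3 2,4-bis(benzyloxy)-1-(2-methoxyethenyl)benzene
Product: 4 [2,4-bis(benzyloxy)phenyl]acetaldehyde
Conditions: 2 M aq. HCl, THF, rt to 40 °C; crude aldehyde used at once
Reagents that add atoms: water, O
Why: Acid-catalysed enol ether hydrolysis (C-protonation, hydration of the oxocarbenium ion, loss of methanol) should unmask the arylacetaldehyde while benzyl aryl ethers survive dilute acid, and immediate use limits self-aldol reaction.

Step 3
Reactants: 5 methyltriphenylphosphonium bromide; 6 methyl methoxyacetate
Product: 7 1-methoxy-3-(triphenyl-λ5-phosphanylidene)propan-2-one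
Conditions: n-BuLi, THF, 0 °C (ylide, 2 equiv); then 6, −78 °C to rt
Reagents that add atoms: none
Why: C-acylation of methylidenetriphenylphosphorane by an ester gives the stabilised acyl ylide, because the acylphosphonium ion formed is deprotonated at once by the released methoxide or by the second equivalent of ylide, which returns as the phosphonium salt (transylidation).

Step 4
Reactants: 4 [2,4-bis(benzyloxy)phenyl]acetaldehyde; 7 1-methoxy-3-(triphenyl-λ5-phosphanylidene)propan-2-one
Product: 8 (3E)-5-[2,4-bis(benzyloxy)phenyl]-1-methoxypent-3-en-2-one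
Conditions: CH2Cl2, rt
Reagents that add atoms: none
Why: Wittig olefination with a stabilised acyl ylide runs without added base, which spares the enolisable aldehyde and the γ-benzylic enone, and should give the (E)-alkene through the favoured anti oxaphosphetane.

Step 5
Reactants: 8 (3E)-5-[2,4-bis(benzyloxy)phenyl]-1-methoxypent-3-en-2-one; 9 4-(benzyloxy)-3-methoxyphenylboronic acid
Product: 10 (4R)-4-[4-(benzyloxy)-3-methoxyphenyl]-5-[2,4-bis(benzyloxy)phenyl]-1-methoxypentan-2-one
Conditions: [Rh(nbd)2]BF4 (3 mol%), (S)-BINAP (3.3 mol%), Et3N, 1,4-dioxane/H2O (10:1), 30–40 °C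
Reagents that add atoms: none
Why: In this Hayashi–Miyaura 1,4-addition the aryl–rhodium–BINAP species inserts the (E)-enone and the oxa-π-allyl rhodium is hydrolysed; (S)-BINAP should deliver the aryl group to the Re face of C4 (the sense in which (R)-BINAP gives (S)-3-arylbutanoates from (E)-crotonates), setting C4 as R, and any β,γ-isomer formed by the amine stays in equilibrium with 8 and is drained through it.

Step 6
Reactants: 10 (4R)-4-[4-(benzyloxy)-3-methoxyphenyl]-5-[2,4-bis(benzyloxy)phenyl]-1-methoxypentan-2-one; 11 sodium nitromalonaldehyde (monohydrate)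
Product: 12 2-{(1S)-1-[4-(benzyloxy)-3-methoxyphenyl]-2-[2,4-bis(benzyloxy)phenyl]ethyl}-6-methoxy-4-nitrophenol
Conditions: NaOH (2 equiv), EtOH/THF/H2O, rt, 3–5 d, N2; then 1 M HCl to pH 3
Reagents that add atoms: none
Why: Hydroxide forms the enolate at C1 or C3 of 10, which adds to one formyl carbon of nitromalonaldehyde and dehydrates (aldol condensation); the other α-carbon then adds to the remaining formyl group in a 6-(enolexo)-exo-trig aldol closure, and loss of water with tautomerisation of the 4-nitrocyclohexadienone gives the 4-nitrophenolate, whose aromaticity and low basicity make the sequence irreversible. The closest known reaction type is the classical condensation of sodium nitromalonaldehyde with ketones bearing two α-methylene groups (acetone, dibenzyl ketone, cycloalkanones) to give 2,6-disubstituted 4-nitrophenols. The carbonyl carbon becomes C2–OH, C1 of 10 becomes C3–OMe, C3 of 10 becomes C1 and the nitro-bearing carbon becomes C5, so the two new bonds are C3–C4 and C1–C6 of ring B. No stereocentre is created; the existing one is β to the carbonyl group and untouched by enolisation, the only conceivable leak being vinylogous deprotonation in the open-chain alkylidene intermediate, which room temperature and fast ring closure should suppress. No regiochemical choice exists because both α-carbons and both formyl carbons end in the ring, and cross-condensation should win over self-aldol reaction of 10 because the nitromalonaldehyde anion is the only aldehyde present and cannot enolise. The benzyl ethers are inert to aqueous hydroxide.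

Step 7
Reactants: 12 2-{(1S)-1-[4-(benzyloxy)-3-methoxyphenyl]-2-[2,4-bis(benzyloxy)phenyl]ethyl}-6-methoxy-4-nitrophenol
Product: 13 4-[(2S)-2-(4-hydroxy-3-methoxyphenyl)-2-(2-hydroxy-3-methoxy-5-nitrophenyl)ethyl]benzene-1,3-diol
Conditions: BCl3 (1 M in CH2Cl2), pentamethylbenzene, CH2Cl2, −78 °C; MeOH quench, aqueous work-up
Reagents that add atoms: none
Why: In this Lewis-acid debenzylation BCl3 should ionise the aryl benzyl ethers at −78 °C, where aryl methyl ethers and the nitro group are untouched, while pentamethylbenzene traps the benzyl cation by Friedel–Crafts alkylation before it can attack rings A and C; no alkene is present yet.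

Step 8
Reactants: 13 4-[(2S)-2-(4-hydroxy-3-methoxyphenyl)-2-(2-hydroxy-3-methoxy-5-nitrophenyl)ethyl]benzene-1,3-diol
Product: 14 4-[(2S)-2-(4-acetoxy-3-methoxyphenyl)-2-(2-acetoxy-3-methoxy-5-nitrophenyl)ethyl]-1,3-phenylene diacetate
Conditions: Ac2O, pyridine, DMAP (cat.), CH2Cl2, 0 °C to rt
Reagents that add atoms: acetic anhydride, CC(=O)OC(C)=O
Why: DMAP-catalysed O-acylation should cap all four phenols, the hindered nitrophenol included, giving esters that withstand the diazotisation and palladium steps and lower the nucleophilicity of rings A and C.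

Step 9
Reactants: 14 4-[(2S)-2-(4-acetoxy-3-methoxyphenyl)-2-(2-acetoxy-3-methoxy-5-nitrophenyl)ethyl]-1,3-phenylene diacetate
Product: 15 4-[(2S)-2-(4-acetoxy-3-methoxyphenyl)-2-(2-acetoxy-5-amino-3-methoxyphenyl)ethyl]-1,3-phenylene diacetate
Conditions: H2 (1 atm), 10% Pd/C (palladium on carbon), EtOAc, rt; used at once
Reagents that add atoms: none
Why: Catalytic hydrogenation of an aromatic nitro group under neutral conditions should leave aryl acetates and methyl ethers intact (no benzyl ether or alkene remains), and prompt use avoids acetyl migration to nitrogen.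

Step 10
Reactants: 15 4-[(2S)-2-(4-acetoxy-3-methoxyphenyl)-2-(2-acetoxy-5-amino-3-methoxyphenyl)ethyl]-1,3-phenylene diacetate; 16 5-ethenyl-1,3-phenylene diacetate (3,5-diacetoxystyrene)
Product: 18 4-[(2S)-2-(4-acetoxy-3-methoxyphenyl)-2-{2-acetoxy-5-[(E)-2-(3,5-diacetoxyphenyl)ethenyl]-3-methoxyphenyl}ethyl]-1,3-phenylene diacetate, via arenediazonium tetrafluoroborate 17 (not isolated)
Conditions: NOBF4 (1.05 equiv), MeCN, −30 to 0 °C; then 16, Pd(OAc)2 (5 mol%), NaOAc, MeCN, rt
Reagents that add atoms: nitrosonium tetrafluoroborate, N#[O+].F[B-](F)(F)F (its nitrogen and the tetrafluoroborate ion stand in 17 only)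
Why: Anhydrous diazotisation by the nitrosonium ion is followed by a Heck–Matsuda reaction, in which oxidative addition of the diazonium ion to zerovalent palladium, insertion of the styrene at its terminal carbon and syn β-hydride elimination should give the (E)-stilbene without phosphine or strong base, leaving the acetates and the benzylic stereocentre untouched.

Step 11
Reactants: 18 4-[(2S)-2-(4-acetoxy-3-methoxyphenyl)-2-{2-acetoxy-5-[(E)-2-(3,5-diacetoxyphenyl)ethenyl]-3-methoxyphenyl}ethyl]-1,3-phenylene diacetate
Product: 19 4-[(2S)-2-{5-[(E)-2-(3,5-dihydroxyphenyl)ethenyl]-2-hydroxy-3-methoxyphenyl}-2-(4-hydroxy-3-methoxyphenyl)ethyl]benzene-1,3-diol (CNP0254096.1)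
Conditions: K2CO3 (0.5 equiv), degassed MeOH, 0 °C to rt, Ar; then AcOH to pH 5
Reagents that add atoms: none
Why: Base-catalysed transesterification (Zemplén-type methanolysis) of aryl acetates is fast at or below room temperature and should touch neither the methyl ethers, the (E)-alkene nor the diarylmethine stereocentre, with air excluded because the phenolates are oxidisable.

Compound list
1 | 2,4-bis(benzyloxy)benzaldehyde | O=Cc1ccc(OCc2ccccc2)cc1OCc1ccccc1 | starting material
2 | (methoxymethyl)triphenylphosphonium chloride | COC[P+](c1ccccc1)(c1ccccc1)c1ccccc1.[Cl-] | starting material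
3 | 2,4-bis(benzyloxy)-1-(2-methoxyethenyl)benzene (E/Z mixture) | COC=Cc1ccc(OCc2ccccc2)cc1OCc1ccccc1 | intermediate
4 | [2,4-bis(benzyloxy)phenyl]acetaldehyde | O=CCc1ccc(OCc2ccccc2)cc1OCc1ccccc1 | intermediate
5 | methyltriphenylphosphonium bromide | C[P+](c1ccccc1)(c1ccccc1)c1ccccc1.[Br-] | starting material
6 | methyl methoxyacetate | COCC(=O)OC | starting material
7 | 1-methoxy-3-(triphenyl-λ5-phosphanylidene)propan-2-one | COCC(=O)C=P(c1ccccc1)(c1ccccc1)c1ccccc1 | intermediate
8 | (3E)-5-[2,4-bis(benzyloxy)phenyl]-1-methoxypent-3-en-2-one | COCC(=O)/C=C/Cc1ccc(OCc2ccccc2)cc1OCc1ccccc1 | intermediate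
9 | 4-(benzyloxy)-3-methoxyphenylboronic acid | COc1cc(B(O)O)ccc1OCc1ccccc1 | starting material
10 | (4R)-4-[4-(benzyloxy)-3-methoxyphenyl]-5-[2,4-bis(benzyloxy)phenyl]-1-methoxypentan-2-one | COc1cc([C@H](Cc2ccc(OCc3ccccc3)cc2OCc2ccccc2)CC(=O)COC)ccc1OCc1ccccc1 | intermediate
11 | sodium nitromalonaldehyde (used as the monohydrate) | O=CC(=C[O-])[N+](=O)[O-].[Na+] | starting material
12 | 2-{(1S)-1-[4-(benzyloxy)-3-methoxyphenyl]-2-[2,4-bis(benzyloxy)phenyl]ethyl}-6-methoxy-4-nitrophenol | COc1cc([C@H](Cc2ccc(OCc3ccccc3)cc2OCc2ccccc2)c2cc([N+](=O)[O-])cc(OC)c2O)ccc1OCc1ccccc1 | intermediate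
13 | 4-[(2S)-2-(4-hydroxy-3-methoxyphenyl)-2-(2-hydroxy-3-methoxy-5-nitrophenyl)ethyl]benzene-1,3-diol | COc1cc([C@H](Cc2ccc(O)cc2O)c2cc([N+](=O)[O-])cc(OC)c2O)ccc1O | intermediate
14 | 4-[(2S)-2-(4-acetoxy-3-methoxyphenyl)-2-(2-acetoxy-3-methoxy-5-nitrophenyl)ethyl]-1,3-phenylene diacetate | COc1cc([C@H](Cc2ccc(OC(C)=O)cc2OC(C)=O)c2cc([N+](=O)[O-])cc(OC)c2OC(C)=O)ccc1OC(C)=O | intermediate
15 | 4-[(2S)-2-(4-acetoxy-3-methoxyphenyl)-2-(2-acetoxy-5-amino-3-methoxyphenyl)ethyl]-1,3-phenylene diacetate | COc1cc([C@H](Cc2ccc(OC(C)=O)cc2OC(C)=O)c2cc(N)cc(OC)c2OC(C)=O)ccc1OC(C)=O | intermediate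
16 | 5-ethenyl-1,3-phenylene diacetate (3,5-diacetoxystyrene) | C=Cc1cc(OC(C)=O)cc(OC(C)=O)c1 | starting material
17 | 4-acetoxy-3-{(1S)-1-(4-acetoxy-3-methoxyphenyl)-2-[2,4-bis(acetoxy)phenyl]ethyl}-5-methoxybenzenediazonium tetrafluoroborate | COc1cc([C@H](Cc2ccc(OC(C)=O)cc2OC(C)=O)c2cc([N+]#N)cc(OC)c2OC(C)=O)ccc1OC(C)=O.F[B-](F)(F)F | intermediate
18 | 4-[(2S)-2-(4-acetoxy-3-methoxyphenyl)-2-{2-acetoxy-5-[(E)-2-(3,5-diacetoxyphenyl)ethenyl]-3-methoxyphenyl}ethyl]-1,3-phenylene diacetate | COc1cc([C@H](Cc2ccc(OC(C)=O)cc2OC(C)=O)c2cc(/C=C/c3cc(OC(C)=O)cc(OC(C)=O)c3)cc(OC)c2OC(C)=O)ccc1OC(C)=O | intermediate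
19 | 4-[(2S)-2-{5-[(E)-2-(3,5-dihydroxyphenyl)ethenyl]-2-hydroxy-3-methoxyphenyl}-2-(4-hydroxy-3-methoxyphenyl)ethyl]benzene-1,3-diol | COc1cc([C@H](Cc2ccc(O)cc2O)c2cc(/C=C/c3cc(O)cc(O)c3)cc(OC)c2O)ccc1O | target

Total step count: 11. Longest linear sequence: 10 steps (from 1 through steps 1, 2 and 4–11); step 3 is a one-step side branch.

Steps most likely to fail

Step 6. The double condensation may stall, because the lipophilic ketone and the weakly electrophilic nitromalonaldehyde anion meet only in aqueous base. Self-aldol reaction of the ketone or erosion of configuration by vinylogous deprotonation could then compete. The fallback sets out from 10 and returns at 12. It replaces the open-chain dialdehyde by 1-methyl-3,5-dinitropyridin-2(1H)-one, a masked nitromalonaldehyde, with Et3N in EtOH or pyridine at 60–70 °C. In this known ring transformation the ketone enolate adds at C4 and then at C6 of the pyridone, and the bicyclic adduct expels N-methyl-2-nitroacetamide to leave the 2,6-disubstituted 4-nitrophenol 12. The same two ring B bonds are formed without aqueous hydroxide, and no new compound arises on this way (F0).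

Step 10. The unisolated, electron-rich diazonium ion may be lost to reduction, solvolysis or azo coupling before palladium captures it, and residual nitrosating agent may attack the styrene. The fallback sets out from 15 and returns at 18. The amine is diazotised as before and the solution is quenched with aqueous KI (iododediazoniation), giving 4-[(2S)-2-(4-acetoxy-3-methoxyphenyl)-2-(2-acetoxy-5-iodo-3-methoxyphenyl)ethyl]-1,3-phenylene diacetate F1, a stable compound that can be purified. A conventional Mizoroki–Heck coupling of F1 with 16 (Pd(OAc)2, P(o-tol)3, Et3N, DMF, 90 °C) should then give 18.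

Step 5. Enantiofacial discrimination may be incomplete, or the C3–C4 double bond may migrate into conjugation with ring C in the basic aqueous medium faster than the aryl group is transferred. The fallback sets out from 8 and returns at 10. Aprotic conjugate addition of [4-(benzyloxy)-3-methoxyphenyl]magnesium bromide (from 1-(benzyloxy)-4-bromo-2-methoxybenzene and Mg) with CuBr·SMe2 and Me3SiCl in THF at −78 °C, followed by mild acidic work-up, should give racemic 4-[4-(benzyloxy)-3-methoxyphenyl]-5-[2,4-bis(benzyloxy)phenyl]-1-methoxypentan-2-one F2. Preparative chromatography of F2 on a chiral stationary phase (amylose carbamate type) then delivers the (4R)-enantiomer 10.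

Further compounds
F0 | step 6 | none | none
F1 | step 10 | 4-[(2S)-2-(4-acetoxy-3-methoxyphenyl)-2-(2-acetoxy-5-iodo-3-methoxyphenyl)ethyl]-1,3-phenylene diacetate | COc1cc([C@H](Cc2ccc(OC(C)=O)cc2OC(C)=O)c2cc(I)cc(OC)c2OC(C)=O)ccc1OC(C)=O
F2 | step 5 | racemic 4-[4-(benzyloxy)-3-methoxyphenyl]-5-[2,4-bis(benzyloxy)phenyl]-1-methoxypentan-2-one | COc1cc(C(Cc2ccc(OCc3ccccc3)cc2OCc2ccccc2)CC(=O)COC)ccc1OCc1ccccc1
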